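**Plan**

1. The coumarin is cut at C3=C4 and at O1–C2 (Knoevenagel condensation, then lactonisation). This gives a lactol that masks 2,4-dihydroxy-6-(2-hydroxypropyl)-3,5-dimethylbenzaldehyde, and a (dihydropyranonyl)acetic ester.
2. The dihydropyranone is cut at O1–C6 and C4–C5. Its O1–C2H(CH3)–C3H2–C4(=O) array is the complete ring of 4-methyloxetan-2-one, and C5=C6 is the enolised CH2–C(=O) end of an acetoacetate. The six-membered ring is therefore the β-lactone with two carbons inserted into its acyl–oxygen bond (4 → 6 ring expansion). The acetoacetate ester is the activating group and later becomes the coumarin C2 carbonyl.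
3. The lactol is cut at aryl–CH2 (ortho-lithiated benzamide plus epoxide) and at the amide carbon (directed metalation of 1,3-dimethoxy-2,4-dimethylbenzene).
4. Forward order: arene → benzamide → dihydroisocoumarin ring → lactol (steps 1–5); β-lactone → dihydropyranone (step 6); the coumarin pyranone ring is closed last and joins the two halves (step 7).
5. Stereochemistry: C2 of the dihydropyranone (R) is C4 of (R)-β-butyrolactone; the side-chain carbinol (S) is C2 of (S)-propylene oxide. No bond to either stereocentre is broken in the route.

Key step: step 6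

Assumption: 2,4-dimethoxy-3-methylbenzaldehyde, (S)-propylene oxide, methyl acetoacetate and (R)-β-butyrolactone are taken as purchased; everything else is made.

**Route**

Step 1
Reactants: 1 2,4-dimethoxy-3-methylbenzaldehyde
Product: 2 1,3-dimethoxy-2,4-dimethylbenzene
Conditions: H2 (1 atm), 10% Pd/C, AcOH, cat. HCl, rt
Reagents that add atoms: none
Why: Catalytic hydrogenolysis of an electron-rich aryl aldehyde through the benzylic alcohol to the methyl arene is a standard benzylic C–O reduction in acidic medium, and the aryl methyl ethers are inert to it.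

Step 2
Reactants: 2 1,3-dimethoxy-2,4-dimethylbenzene
Product: 4 N,N-diethyl-2,4-dimethoxy-3,5-dimethylbenzamide, via aryllithium 3 (not isolated)
Conditions: n-BuLi, TMEDA, Et2O, 0 °C → rt; then ClC(O)NEt2, −78 °C → rt
Reagents that add atoms: diethylcarbamoyl chloride, CCN(CC)C(Cl)=O
Why: Directed ortho-metalation: the C1 methoxy group should direct n-BuLi/TMEDA to the only ring position ortho to an OMe group (C6), and acylation of the aryllithium by the carbamoyl chloride installs the tertiary amide that serves as the next directing group.

Step 3
Reactants: 4 N,N-diethyl-2,4-dimethoxy-3,5-dimethylbenzamide; 5 (S)-propylene oxide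
Product: 8 (3S)-6,8-dimethoxy-3,5,7-trimethyl-3,4-dihydro-1H-isochromen-1-one, via aryllithium 6 (not isolated), via hydroxy amide 7 (not isolated)
Conditions: s-BuLi, TMEDA, THF, −78 °C; then 5, BF3·OEt2 (3 equiv), −78 °C; aq. NH4Cl; then TsOH·H2O (1.2 equiv), PhMe, reflux
Reagents that add atoms: none
Why: Amide-directed ortho-lithiation should occur at the single free ortho position, BF3-assisted SN2 opening of the epoxide at its CH2 terminus leaves the (S) stereocentre untouched, and acid-promoted lactonisation of the δ-hydroxy amide expels diethylamine with retention at the carbinol carbon.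

Step 4
Reactants: 8 (3S)-6,8-dimethoxy-3,5,7-trimethyl-3,4-dihydro-1H-isochromen-1-one
Product: 9 (3S)-6,8-dihydroxy-3,5,7-trimethyl-3,4-dihydro-1H-isochromen-1-one
Conditions: BBr3 (3.5 equiv), CH2Cl2, −78 → 0 °C; then H2O
Reagents that add atoms: none
Why: BBr3 cleavage of aryl methyl ethers is the standard demethylation of methoxy-dihydroisocoumarins (the peri 8-OMe is assisted by chelation to the lactone carbonyl, the 6-OMe is twisted out of plane by its two ortho methyl groups), and at low temperature the secondary alkyl C–O bond of the lactone should not be touched.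

Step 5
Reactants: 9 (3S)-6,8-dihydroxy-3,5,7-trimethyl-3,4-dihydro-1H-isochromen-1-one
Product: 10 (3S)-3,5,7-trimethyl-3,4-dihydro-1H-isochromene-1,6,8-triol (lactol, mixture of C1 epimers, used crude)
Conditions: DIBAL-H (4 equiv), THF/PhMe, −78 °C; Rochelle salt
Reagents that add atoms: none
Why: Partial reduction of a lactone to the lactol with DIBAL-H at low temperature; the two phenols are first converted into aluminium phenoxides (hence the excess), and the tetrahedral aluminate should survive until work-up, so that over-reduction is avoided.

Step 6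
Reactants: 11 methyl acetoacetate; 12 (R)-β-butyrolactone [(4R)-4-methyloxetan-2-one]
Product: 15 methyl 2-[(2R)-2-methyl-4-oxo-3,4-dihydro-2H-pyran-6-yl]acetate, via dianion 13 (not isolated), via triketide ester 14 (not isolated)
Conditions: 11 (2.2 equiv), LDA (commercial solution, 4.4 equiv), THF, 0 °C; then 12 (1 equiv), −78 → −20 °C; aq. HCl; then TsOH·H2O (10 mol%), CH2Cl2, MgSO4, rt
Reagents that add atoms: none
Why: The γ-carbon of dianion 13, its most basic and nucleophilic site, should add to the strained lactone carbonyl of 12 and the tetrahedral intermediate collapses with acyl–oxygen fission, which frees the ring oxygen as the C7 hydroxyl of diketo ester 14; under acid this hydroxyl adds to the C3 ketone and water is lost, so the four-membered oxetan-2-one re-closes around the two inserted carbons as the six-membered 2,3-dihydro-4H-pyran-4-one (net two-carbon ring expansion). The closest known reaction types are the Claisen-type C-acylation of lithium ester enolates and related carbanions by β-lactones at the acyl carbon, the γ-acylation of acetoacetate dianions by esters, and the acid-catalysed cyclodehydration of δ-hydroxy-β-diketones to dihydropyranones. The ring closes by 6-exo-trig attack of the hydroxyl on the ketone carbon (hemiketal), followed by dehydration to the endocyclic vinylogous ester. No stereocentre is created: C2 of the pyranone is C4 of (R)-12, none of whose bonds is broken, so the (R) configuration is carried over. The step needs acyl attack in preference to SN2 attack at C4 or α-deprotonation of the lactone, which the hard lithium carbanion, the secondary methyl-bearing C4 and the low temperature should secure; it also needs closure onto C3 instead of pyrone formation through the ester, which the acidic conditions and the fact that only the C3 ketone lies at six-ring distance from the hydroxyl should secure.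

Step 7
Reactants: 10 (3S)-3,5,7-trimethyl-3,4-dihydro-1H-isochromene-1,6,8-triol; 15 methyl 2-[(2R)-2-methyl-4-oxo-3,4-dihydro-2H-pyran-6-yl]acetate
Product: 18 7-hydroxy-5-[(2S)-2-hydroxypropyl]-6,8-dimethyl-3-[(2R)-2-methyl-4-oxo-3,4-dihydro-2H-pyran-6-yl]-2H-chromen-2-one, via hydroxy aldehyde 16 (not isolated), via Knoevenagel adduct 17 (not isolated)
Conditions: piperidine (20 mol%), AcOH (20 mol%), EtOH, 50 °C
Reagents that add atoms: none
Why: Knoevenagel condensation of the latent salicylaldehyde (lactol opening to 16, activated as its piperidinium ion) with the doubly activated methylene of 15 (ester plus vinylogous ketone), followed by lactonisation of the ortho phenol onto the methyl ester, is the classical coumarin synthesis, and the mild buffered amine catalyst should leave both stereocentres untouched.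

**Compound list**

1 | 2,4-dimethoxy-3-methylbenzaldehyde | COc1ccc(C=O)c(OC)c1C | starting material
2 | 1,3-dimethoxy-2,4-dimethylbenzene | COc1ccc(C)c(OC)c1C | intermediate
3 | (2,4-dimethoxy-3,5-dimethylphenyl)lithium (formed in the flask) | [Li]c1cc(C)c(OC)c(C)c1OC | intermediate
4 | N,N-diethyl-2,4-dimethoxy-3,5-dimethylbenzamide | CCN(CC)C(=O)c1cc(C)c(OC)c(C)c1OC | intermediate
5 | (S)-propylene oxide [(2S)-2-methyloxirane] | C[C@H]1CO1 | starting material
6 | [2-(diethylcarbamoyl)-3,5-dimethoxy-4,6-dimethylphenyl]lithium (formed in the flask) | CCN(CC)C(=O)c1c([Li])c(C)c(OC)c(C)c1OC | intermediate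
7 | N,N-diethyl-2-[(2S)-2-hydroxypropyl]-4,6-dimethoxy-3,5-dimethylbenzamide (formed in the flask) | CCN(CC)C(=O)c1c(C[C@H](C)O)c(C)c(OC)c(C)c1OC | intermediate
8 | (3S)-6,8-dimethoxy-3,5,7-trimethyl-3,4-dihydro-1H-isochromen-1-one | C[C@H]1Cc2c(C)c(OC)c(C)c(OC)c2C(=O)O1 | intermediate
9 | (3S)-6,8-dihydroxy-3,5,7-trimethyl-3,4-dihydro-1H-isochromen-1-one | C[C@H]1Cc2c(C)c(O)c(C)c(O)c2C(=O)O1 | intermediate
10 | (3S)-3,5,7-trimethyl-3,4-dihydro-1H-isochromene-1,6,8-triol (lactol, C1 epimers) | C[C@H]1Cc2c(C)c(O)c(C)c(O)c2C(O)O1 | intermediate
11 | methyl acetoacetate | COC(=O)CC(C)=O | starting material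
12 | (R)-β-butyrolactone [(4R)-4-methyloxetan-2-one] | C[C@@H]1CC(=O)O1 | starting material
13 | dilithium dianion of methyl acetoacetate (formed in the flask) | [Li+].[Li+].[CH2-]C(=O)[CH-]C(=O)OC | intermediate
14 | methyl (7R)-7-hydroxy-3,5-dioxooctanoate (formed in the flask) | COC(=O)CC(=O)CC(=O)C[C@@H](C)O | intermediate
15 | methyl 2-[(2R)-2-methyl-4-oxo-3,4-dihydro-2H-pyran-6-yl]acetate | COC(=O)CC1=CC(=O)C[C@@H](C)O1 | intermediate
16 | 2,4-dihydroxy-6-[(2S)-2-hydroxypropyl]-3,5-dimethylbenzaldehyde (open form of 10, formed in the flask) | O=Cc1c(O)c(C)c(O)c(C)c1C[C@H](C)O | intermediate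
17 | methyl 3-{2,4-dihydroxy-6-[(2S)-2-hydroxypropyl]-3,5-dimethylphenyl}-2-[(2R)-2-methyl-4-oxo-3,4-dihydro-2H-pyran-6-yl]prop-2-enoate (E/Z mixture, formed in the flask; the Z isomer lactonises) | COC(=O)C(=Cc1c(O)c(C)c(O)c(C)c1C[C@H](C)O)C1=CC(=O)C[C@@H](C)O1 | intermediate
18 | 7-hydroxy-5-[(2S)-2-hydroxypropyl]-6,8-dimethyl-3-[(2R)-2-methyl-4-oxo-3,4-dihydro-2H-pyran-6-yl]-2H-chromen-2-one | Cc1c(O)c(C)c2oc(=O)c(C3=CC(=O)C[C@@H](C)O3)cc2c1C[C@H](C)O | target

**Step count and risks**

Total steps: 7. Longest linear sequence: 6 (steps 1–5, then step 7); step 6 is a one-step side branch.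

Steps most likely to fail:

1. Step 6. The dianion may attack the lactone at the wrong site (SN2 opening at C4 to a carboxylate, or α-deprotonation followed by β-elimination to crotonate) instead of transferring the acyl group, and proton transfer from the acidic product may quench the dianion. Fallback, setting out from 12 and 11 and coming back at 15: the lactone 12 is opened at the acyl carbon with N,O-dimethylhydroxylamine hydrochloride and Me2AlCl (CH2Cl2, 0 °C) to (3R)-3-hydroxy-N-methoxy-N-methylbutanamide F1. This is silylated (TBSCl, imidazole, DMF) to (3R)-3-[(tert-butyldimethylsilyl)oxy]-N-methoxy-N-methylbutanamide F2. The dianion 13 made from 11 is then acylated by this Weinreb amide, which cannot alkylate (THF, −78 → 0 °C), to methyl (7R)-7-[(tert-butyldimethylsilyl)oxy]-3,5-dioxooctanoate F3. Aqueous HF in MeCN removes the silyl group and closes the ring with loss of water to give 15.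

2. Step 3. The hindered ortho-lithiated amide may open the epoxide slowly or at the wrong carbon, may condense with the amide of a second molecule on warming, or metalation may occur at a methyl group instead of the ring. Fallback, setting out from 4 and coming back at 7: the ortho-lithiated amide 6 is quenched with MeI to N,N-diethyl-2,4-dimethoxy-3,5,6-trimethylbenzamide F4. Lateral lithiation of the methyl group ortho to the amide (s-BuLi, TMEDA, THF, −78 °C) and acylation with N-methoxy-N-methylacetamide give N,N-diethyl-2,4-dimethoxy-3,5-dimethyl-6-(2-oxopropyl)benzamide F5. A Prelog-selective ketoreductase (NADP+, iPrOH, buffer) reduces the ketone to the (S)-alcohol 7, which is lactonised with TsOH as in the second half of step 3 to give 8.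

3. Step 7. The lactol may unmask slowly, the amine may open the vinylogous ester of the dihydropyranone, and configuration at C2 of the pyranone may be lost through reversible β-elimination and oxa-Michael re-addition under basic conditions. Fallback, setting out from 14 and 10 and coming back at 18: 14, isolated after the acidic quench of step 6 before the TsOH treatment, is enol-lactonised with DBU in toluene to 4-hydroxy-6-[(2R)-2-hydroxypropyl]-2H-pyran-2-one F6. This much more acidic partner condenses with 10 under nearly neutral conditions (cat. piperidine, EtOH, 50 °C); the ortho phenol then opens the pyrone lactone (translactonisation) to give 7-hydroxy-3-[(5R)-5-hydroxy-3-oxohexanoyl]-5-[(2S)-2-hydroxypropyl]-6,8-dimethyl-2H-chromen-2-one F7. TFA in CH2Cl2 closes the dihydropyranone by cyclodehydration of the δ-hydroxy-β-diketone to give 18, so that the finished dihydropyranone is never exposed to base.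

**Further compounds**

F1 | step 6 | (3R)-3-hydroxy-N-methoxy-N-methylbutanamide | CON(C)C(=O)C[C@@H](C)O
F2 | step 6 | (3R)-3-[(tert-butyldimethylsilyl)oxy]-N-methoxy-N-methylbutanamide | CON(C)C(=O)C[C@@H](C)O[Si](C)(C)C(C)(C)C
F3 | step 6 | methyl (7R)-7-[(tert-butyldimethylsilyl)oxy]-3,5-dioxooctanoate | COC(=O)CC(=O)CC(=O)C[C@@H](C)O[Si](C)(C)C(C)(C)C
F4 | step 3 | N,N-diethyl-2,4-dimethoxy-3,5,6-trimethylbenzamide | CCN(CC)C(=O)c1c(C)c(C)c(OC)c(C)c1OC
F5 | step 3 | N,N-diethyl-2,4-dimethoxy-3,5-dimethyl-6-(2-oxopropyl)benzamide | CCN(CC)C(=O)c1c(CC(C)=O)c(C)c(OC)c(C)c1OC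
F6 | step 7 | 4-hydroxy-6-[(2R)-2-hydroxypropyl]-2H-pyran-2-one | O=C1C=C(O)C=C(C[C@@H](C)O)O1
F7 | step 7 | 7-hydroxy-3-[(5R)-5-hydroxy-3-oxohexanoyl]-5-[(2S)-2-hydroxypropyl]-6,8-dimethyl-2H-chromen-2-one | Cc1c(O)c(C)c2oc(=O)c(C(=O)CC(=O)C[C@@H](C)O)cc2c1C[C@H](C)O
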